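**Plan**
- Retrosynthesis: the first cut is the bond from the guaiacyl ring carbon para to OH to C2 of the furan ring, giving arylboronate 8 and 2-chloro-3-formylbenzofuran 7. The second cut removes C3–CHO and C2–Cl together, back to lactone 5. The third opens the lactone (O1–C2) and cuts C3–C3a, back to phenol 1 and glyoxylic acid.
- Enabling feature: C2 sits between ring O1 and the C3 formyl group, so it is the O-bearing β-carbon of the C2=C3–CHO enal, a vinylogous acyl carbon. Its precursor is the C2 carbonyl next to the acidic C3 methylene of a benzofuran-2(3H)-one, which one chloroformylation converts into C2–Cl and C3–CHO.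
- Forward order: the phenoxide adds to glyoxylate (C3–C3a bond); hydrogenolysis and lactonisation close the five-membered O1–C2–C3 ring, with the side-chain OH masked as acetate in the same pot; chloroformylation aromatises the furan; the guaiacyl ring is joined at C2; methanolysis removes the acetate.
- Stereochemistry: the target has no stereocentre, so none has to be set.

Key step: step 4

Remark on the chemistry: the target is achiral (no stereocentre, no stereogenic double bond), so it is made as such; the one stereocentre that appears on the way (carbinol carbon of 3) is racemic and is erased in step 2.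

**Step 1**
Reactants: 1 4-(3-hydroxypropyl)-2-methoxyphenol (dihydroconiferyl alcohol); 2 glyoxylic acid (50 % aqueous solution)
Product: 3 2-hydroxy-2-[2-hydroxy-5-(3-hydroxypropyl)-3-methoxyphenyl]acetic acid (racemic)
Conditions: 2 (1.5 equiv), NaOH (3.5 equiv), H2O, N2, 25–35 °C; then HCl to pH 1, EtOAc extraction; crude used directly
Reagents that add atoms: none
Why: Aldol-type ortho-hydroxyalkylation of a phenoxide by glyoxylate; the para position of 1 is blocked by the side chain and the other ortho position by OMe, so the phenoxide should react only through C6, giving the mandelic acid as a racemate.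

**Step 2**
Reactants: 3 2-hydroxy-2-[2-hydroxy-5-(3-hydroxypropyl)-3-methoxyphenyl]acetic acid
Product: 5 3-(7-methoxy-2-oxo-2,3-dihydro-1-benzofuran-5-yl)propyl acetate, via arylacetic acid 4 (not isolated)
Conditions: H2 (4 bar), 10 % Pd/C, AcOH, H2SO4 (0.2 equiv), 70 °C; filter; concentrate, PhMe azeotrope
Reagents that add atoms: acetic acid CC(=O)O
Why: Acid-promoted Pd-catalysed hydrogenolysis of the benzylic C–OH of a mandelic acid should give arylacetic acid 4; under the same Fischer esterification conditions the solvent acetylates the primary alcohol and the ortho-hydroxy acid closes to the five-membered lactone once water is removed, while the phenol and the aryl methyl ethers are inert.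

**Step 3**
Reactants: 5 3-(7-methoxy-2-oxo-2,3-dihydro-1-benzofuran-5-yl)propyl acetate
Product: 7 3-(2-chloro-3-formyl-7-methoxy-1-benzofuran-5-yl)propyl acetate, via iminium chloride 6 (not isolated)
Conditions: POCl3 (3 equiv), DMF (6 equiv), ClCH2CH2Cl, 0 → 70 °C; then ice, aq. NaOAc, 20 °C
Reagents that add atoms: N,N-dimethylformamide CN(C)C=O; phosphoryl chloride O=P(Cl)(Cl)Cl; water O
Why: Vilsmeier–Haack–Arnold chloroformylation of an enolisable lactone: the chloromethyleneiminium ion attacks the acidic C3 methylene, the lactone C2=O is exchanged for C2–Cl via its O-phosphorylated enol form with aromatisation of the furan ring, and aqueous work-up hydrolyses iminium 6 to the aldehyde without touching the acetate.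

**Step 4**
Reactants: 7 3-(2-chloro-3-formyl-7-methoxy-1-benzofuran-5-yl)propyl acetate; 8 2-methoxy-4-(4,4,5,5-tetramethyl-1,3,2-dioxaborolan-2-yl)phenol (1.2 equiv)
Product: 9 3-[3-formyl-2-(4-hydroxy-3-methoxyphenyl)-7-methoxy-1-benzofuran-5-yl]propyl acetate
Conditions: Pd(dppf)Cl2·CH2Cl2 (3 mol %), NaHCO3 (3 equiv), DME/H2O 4:1, 75 °C, Ar
Reagents that add atoms: none
Why: Pd(0) inserts into the C2–Cl bond, which is activated like an acyl chloride because C2 is bonded to ring O1 and is the β-carbon of the C2=C3–CHO enal; bicarbonate and water convert boronate 8 into the transferring hydroxyboronate, transmetalation places the guaiacyl group on Pd, and reductive elimination forms the aryl–C2 bond. The closest known reaction type is the Suzuki–Miyaura coupling of β-chlorovinyl aldehydes such as 2-chloro-3-formyl indoles and quinolines with arylboron reagents. No ring is closed and no stereocentre is created. The step needs chemoselectivity for C–C coupling over addition–elimination of phenoxide or hydroxide at C2 and over ester hydrolysis; the weak base keeps the phenol of 8 largely protonated and leaves the acetate intact, while oxidative addition at this activated chloride should be fast. Regiochemistry is fixed on both partners by the positions of Cl and B, and the aldehyde and free phenol are tolerated.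

**Step 5**
Reactants: 9 3-[3-formyl-2-(4-hydroxy-3-methoxyphenyl)-7-methoxy-1-benzofuran-5-yl]propyl acetate
Product: 10 2-(4-hydroxy-3-methoxyphenyl)-5-(3-hydroxypropyl)-7-methoxy-1-benzofuran-3-carbaldehyde
Conditions: K2CO3 (0.5 equiv), MeOH, 25 °C; then aq. NH4Cl
Reagents that add atoms: none
Why: Carbonate-catalysed transesterification with methanol removes the acetate helper; the non-enolisable aldehyde, the phenol and the 2-arylbenzofuran are stable to these mild basic conditions.

**Compound list**
1 | 4-(3-hydroxypropyl)-2-methoxyphenol (dihydroconiferyl alcohol) | COc1cc(CCCO)ccc1O | starting material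
2 | glyoxylic acid | O=CC(=O)O | starting material
3 | 2-hydroxy-2-[2-hydroxy-5-(3-hydroxypropyl)-3-methoxyphenyl]acetic acid (racemic) | COc1cc(CCCO)cc(C(O)C(=O)O)c1O | intermediate
4 | 2-[2-hydroxy-5-(3-hydroxypropyl)-3-methoxyphenyl]acetic acid | COc1cc(CCCO)cc(CC(=O)O)c1O | intermediate (not isolated)
5 | 3-(7-methoxy-2-oxo-2,3-dihydro-1-benzofuran-5-yl)propyl acetate | COc1cc(CCCOC(C)=O)cc2c1OC(=O)C2 | intermediate
6 | N-{[5-(3-acetoxypropyl)-2-chloro-7-methoxy-1-benzofuran-3-yl]methylidene}-N-methylmethanaminium chloride | COc1cc(CCCOC(C)=O)cc2c(C=[N+](C)C)c(Cl)oc12.[Cl-] | intermediate (not isolated)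
7 | 3-(2-chloro-3-formyl-7-methoxy-1-benzofuran-5-yl)propyl acetate | COc1cc(CCCOC(C)=O)cc2c(C=O)c(Cl)oc12 | intermediate
8 | 2-methoxy-4-(4,4,5,5-tetramethyl-1,3,2-dioxaborolan-2-yl)phenol | COc1cc(B2OC(C)(C)C(C)(C)O2)ccc1O | starting material
9 | 3-[3-formyl-2-(4-hydroxy-3-methoxyphenyl)-7-methoxy-1-benzofuran-5-yl]propyl acetate | COc1cc(-c2oc3c(OC)cc(CCCOC(C)=O)cc3c2C=O)ccc1O | intermediate
10 | 2-(4-hydroxy-3-methoxyphenyl)-5-(3-hydroxypropyl)-7-methoxy-1-benzofuran-3-carbaldehyde | COc1cc(-c2oc3c(OC)cc(CCCO)cc3c2C=O)ccc1O | target

Total step count: 5. Longest linear sequence: 5 steps (1 → 3 → 5 → 7 → 9 → 10); 8 is purchased.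

**Steps most likely to fail**

Step 3. The chloroformylation may stop after aminomethylenation of C3 without exchange of the lactone carbonyl oxygen for chloride, or the electron-rich benzo ring may be formylated as well. The fallback sets out from 5 and changes the order of events. Triflation of the lactone enol (Tf2O, i-Pr2NEt, CH2Cl2, −78 → 0 °C) should give 3-(7-methoxy-2-{[(trifluoromethyl)sulfonyl]oxy}-1-benzofuran-5-yl)propyl acetate F1. Suzuki–Miyaura coupling of F1 with 8 (Pd(dppf)Cl2, NaHCO3, DME/H2O, 75 °C) should give 3-[2-(4-hydroxy-3-methoxyphenyl)-7-methoxy-1-benzofuran-5-yl]propyl acetate F2. Vilsmeier–Haack formylation of F2 (POCl3, DMF, 0 → 60 °C, aqueous work-up) should then enter at C3, the most nucleophilic carbon of the 2-arylbenzofuran, and the route is rejoined at 9.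

Step 4. Displacement of the C2 chloride by phenoxide or hydroxide (addition–elimination at the vinylogous acyl carbon) may outrun oxidative addition, and the electron-rich boronate may protodeboronate. The fallback sets out from 7 and uses a base-free, anhydrous Negishi coupling with a masked phenol. Commercial 4-bromo-2-methoxyphenol is silylated (TBSCl, imidazole, DMF) to (4-bromo-2-methoxyphenoxy)(tert-butyl)dimethylsilane F3. Bromine–lithium exchange (n-BuLi, THF, −78 °C) followed by ZnCl2 should give [4-{[tert-butyl(dimethyl)silyl]oxy}-3-methoxyphenyl]zinc chloride F4. Coupling of F4 with 7 (Pd(PPh3)4, THF, 25–50 °C) should give 3-[2-(4-{[tert-butyl(dimethyl)silyl]oxy}-3-methoxyphenyl)-3-formyl-7-methoxy-1-benzofuran-5-yl]propyl acetate F5. K2CO3 in MeOH should then cleave the aryl silyl ether and the acetate together, and the route is rejoined at 10.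

Step 2. The benzylic cation may undergo acid-promoted Friedel–Crafts self-condensation, and C–O hydrogenolysis may stall once the hydroxy acid has closed to the hydroxy lactone. The fallback sets out from 3 and replaces hydrogenolysis by activation and single-electron reduction. Lactonisation and acetylation (Ac2O, cat. H2SO4, 60 °C) should give 3-[3-(acetyloxy)-7-methoxy-2-oxo-2,3-dihydro-1-benzofuran-5-yl]propyl acetate F6 (racemic). Reductive cleavage of the α-acetoxy group of F6 with SmI2 (THF, pivalic acid, −78 °C) should give the lactone, and the route is rejoined at 5.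

**Further compounds**
F1 | step 3 | 3-(7-methoxy-2-{[(trifluoromethyl)sulfonyl]oxy}-1-benzofuran-5-yl)propyl acetate | COc1cc(CCCOC(C)=O)cc2cc(OS(=O)(=O)C(F)(F)F)oc12
F2 | step 3 | 3-[2-(4-hydroxy-3-methoxyphenyl)-7-methoxy-1-benzofuran-5-yl]propyl acetate | COc1cc(-c2cc3cc(CCCOC(C)=O)cc(OC)c3o2)ccc1O
F3 | step 4 | (4-bromo-2-methoxyphenoxy)(tert-butyl)dimethylsilane | COc1cc(Br)ccc1O[Si](C)(C)C(C)(C)C
F4 | step 4 | [4-{[tert-butyl(dimethyl)silyl]oxy}-3-methoxyphenyl]zinc chloride | COc1cc([Zn]Cl)ccc1O[Si](C)(C)C(C)(C)C
F5 | step 4 | 3-[2-(4-{[tert-butyl(dimethyl)silyl]oxy}-3-methoxyphenyl)-3-formyl-7-methoxy-1-benzofuran-5-yl]propyl acetate | COc1cc(-c2oc3c(OC)cc(CCCOC(C)=O)cc3c2C=O)ccc1O[Si](C)(C)C(C)(C)C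
F6 | step 2 | 3-[3-(acetyloxy)-7-methoxy-2-oxo-2,3-dihydro-1-benzofuran-5-yl]propyl acetate (racemic) | COc1cc(CCCOC(C)=O)cc2c1OC(=O)C2OC(C)=O
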